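**Plan**
1. Cuts: the (E)-propenyl group goes back to allyl and C8–H to a phenol (via its triflate). The benzene ring of the benzodioxane is then cut at C5–C6, C7–C8 and C8–C8a (Dötz benzannulation) into a dioxenyl(methoxy)carbene complex of zerovalent chromium, pent-1-en-4-yne and one CO ligand.
2. Enabling feature (numbering O1, C2 aryl, C3 methyl, O4, C4a, C5 OMe, C6, C7 side chain, C8, C8a): the ring-fusion bond C4a–C8a carries both dioxane oxygens. It can therefore enter as the enol-ether C=C of a 5,6-dihydro-1,4-dioxin, with C5–OMe as the carbene carbon on the O4-bearing carbon, C6/C7 as a terminal alkyne and C8 as CO.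
3. The carbene goes back through a vinylstannane and a ketene acetal phosphate to a 1,4-dioxan-2-one (cuts: lactone C–O4 and O1–CH2). The aryl–C2 bond is cut to an aryllithium and a lactic Weinreb amide.
4. Forward: the aryl and lactate pieces are joined, the dioxanone ring is closed and turned into the carbene complex, and the benzene ring is annulated last. Triflation/reduction at C8, olefin isomerisation and desilylation finish the route.
5. Stereochemistry: C3 comes from methyl (R)-lactate, C2 from Felkin–Anh reduction of the α-silyloxy aryl ketone (syn diol, trans on the ring), and the (E)-olefin from thermodynamic isomerisation.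

Key step: step 11

Remark: Ar = 3,5-dimethoxy-4-(triisopropylsilyloxy)phenyl. Benzodioxane locants follow the numbering of line 2 throughout, also where systematic rules would number the ring the other way round. The η6-arene chromium intermediate of the key step is written in line notation as two fragments.

**Route**

Step 1
Reactants: 1 4-bromo-2,6-dimethoxyphenol
Product: 2 (4-bromo-2,6-dimethoxyphenoxy)triisopropylsilane
Conditions: TIPSCl, imidazole, DMF, 23 → 50 °C
Reagents that add atoms: chlorotriisopropylsilane, CC(C)[Si](Cl)(C(C)C)C(C)C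
Why: Imidazole-mediated O-silylation of the phenol gives an aryl TIPS ether that should resist organolithiums, hydride, the acid of step 7 and the palladium and ruthenium steps, and is cleaved by fluoride only at the end.

Step 2
Reactants: 3 methyl (R)-lactate
Product: 4 methyl (R)-2-(tert-butyldimethylsilyloxy)propanoate
Conditions: TBSCl, imidazole, DMF, 0 → 23 °C
Reagents that add atoms: tert-butylchlorodimethylsilane, CC(C)(C)[Si](C)(C)Cl
Why: Standard O-silylation that does not touch the stereocentre; TBS is chosen because it does not chelate (needed in step 5) and is lost under acid far faster than the aryl TIPS ether.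

Step 3
Reactants: 4 methyl (R)-2-(tert-butyldimethylsilyloxy)propanoate
Product: 5 (R)-2-(tert-butyldimethylsilyloxy)-N-methoxy-N-methylpropanamide
Conditions: MeNH(OMe)·HCl, i-PrMgCl, THF, −20 → 0 °C
Reagents that add atoms: N,O-dimethylhydroxylamine hydrochloride, CNOC.Cl
Why: Weinreb amide formation by acyl substitution of the ester with the chloromagnesium amide at low temperature, a non-enolising process that should leave the α-silyloxy stereocentre intact.

Step 4
Reactants: 2 (4-bromo-2,6-dimethoxyphenoxy)triisopropylsilane; 5 (R)-2-(tert-butyldimethylsilyloxy)-N-methoxy-N-methylpropanamide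
Product: 7 (R)-2-(tert-butyldimethylsilyloxy)-1-Ar-propan-1-one, via aryllithium 6 (not isolated)
Conditions: 2, n-BuLi, THF, −78 °C; then 5, −78 → 0 °C; aq. NH4Cl
Reagents that add atoms: none
Why: Bromine–lithium exchange followed by Weinreb ketone synthesis, in which the chelated tetrahedral adduct persists until the quench, so that only one aryl group adds and the α-centre is not enolised.

Step 5
Reactants: 7 (R)-2-(tert-butyldimethylsilyloxy)-1-Ar-propan-1-one
Product: 8 (1R,2R)-2-(tert-butyldimethylsilyloxy)-1-Ar-propan-1-ol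
Conditions: LiBH(s-Bu)3, THF, −78 °C; aq. NH4Cl
Reagents that add atoms: none
Why: Felkin–Anh reduction in which the non-chelating OTBS group lies anti to the bulky hydride and attack passes the small α-hydrogen, which should give the 1,2-syn (threo) alcohol, so the lactate-derived centre sets the new benzylic centre as R.

Step 6
Reactants: 8 (1R,2R)-2-(tert-butyldimethylsilyloxy)-1-Ar-propan-1-ol
Product: 9 ethyl 2-[(1R,2R)-2-(tert-butyldimethylsilyloxy)-1-Ar-propoxy]acetate
Conditions: N2CHCO2Et (slow addition), Rh2(OAc)4 (1 mol %), CH2Cl2, 23 °C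
Reagents that add atoms: ethyl diazoacetate, CCOC(=O)C=[N+]=[N-]
Why: Rhodium-carbenoid O–H insertion etherifies the hindered benzylic alcohol under neutral conditions, which avoids the alkoxide-induced 1,2-silyl migration of a Williamson alkylation and touches neither stereocentre.

Step 7
Reactants: 9 ethyl 2-[(1R,2R)-2-(tert-butyldimethylsilyloxy)-1-Ar-propoxy]acetate
Product: 11 (5R,6R)-5-Ar-6-methyl-1,4-dioxan-2-one, via hydroxy ester 10 (not isolated)
Conditions: p-TsOH·H2O (0.1 equiv), EtOH, 23 °C; then PhMe, 60 °C, −EtOH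
Reagents that add atoms: none
Why: Acid-catalysed ethanolysis should remove the secondary alkyl TBS ether while the aryl TIPS ether stays, and the freed hydroxyl closes the dioxanone by 6-exo-trig transesterification driven by loss of ethanol, which places the carbonyl on the oxygen of the methyl-bearing carbon (the future O4).

Step 8
Reactants: 11 (5R,6R)-5-Ar-6-methyl-1,4-dioxan-2-one
Product: 13 (5R,6R)-5-Ar-6-methyl-5,6-dihydro-1,4-dioxin-2-yl diphenyl phosphate, via potassium enolate 12 (not isolated)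
Conditions: (PhO)2P(O)Cl, HMPA, THF, −78 °C; KN(SiMe3)2 added last
Reagents that add atoms: diphenyl phosphorochloridate, O=P(Cl)(Oc1ccccc1)Oc1ccccc1
Why: O-phosphorylation of the lactone enolate, trapped as it forms, gives the cyclic ketene acetal phosphate and fixes the site of the later carbene on the O4-bearing carbon.

Step 9
Reactants: 13 (5R,6R)-5-Ar-6-methyl-5,6-dihydro-1,4-dioxin-2-yl diphenyl phosphate
Product: 14 trimethyl[(5R,6R)-5-Ar-6-methyl-5,6-dihydro-1,4-dioxin-2-yl]stannane
Conditions: Me3SnSnMe3, Pd(PPh3)4 (5 mol %), LiCl, THF, 65 °C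
Reagents that add atoms: hexamethyldistannane, C[Sn](C)(C)[Sn](C)(C)C
Why: Palladium-catalysed stannylation of a ketene acetal phosphate, by oxidative addition of zerovalent palladium into the C–OP bond, chloride-assisted transmetalation with the distannane and reductive elimination, should give the α-alkoxyvinylstannane without touching the stereocentres.

Step 10
Reactants: 14 trimethyl[(5R,6R)-5-Ar-6-methyl-5,6-dihydro-1,4-dioxin-2-yl]stannane
Product: 17 pentacarbonyl{methoxy[(5R,6R)-5-Ar-6-methyl-5,6-dihydro-1,4-dioxin-2-yl]methylidene}chromium, via vinyllithium 15 (not isolated), via lithium acylchromate 16 (not isolated)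
Conditions: MeLi, THF, −78 °C; Cr(CO)6, −78 → 23 °C; then MeOTf, CH2Cl2, 0 °C
Reagents that add atoms: hexacarbonylchromium, O=C=[Cr](=C=O)(=C=O)(=C=O)(=C=O)=C=O; methyl trifluoromethanesulfonate, COS(=O)(=O)C(F)(F)F
Why: Tin–lithium exchange delivers the α-alkoxyvinyllithium at one defined position, this adds to a CO ligand of Cr(CO)6 to give the acylchromate, and O-methylation with MeOTf completes the classical Fischer carbene synthesis.

Step 11
Reactants: 17 pentacarbonyl{methoxy[(5R,6R)-5-Ar-6-methyl-5,6-dihydro-1,4-dioxin-2-yl]methylidene}chromium; 18 pent-1-en-4-yne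
Product: 20 (2R,3R)-7-allyl-2-Ar-5-methoxy-3-methyl-2,3-dihydro-1,4-benzodioxin-8-ol, via tricarbonylchromium arene complex 19 (not isolated)
Conditions: 18 (2 equiv), THF, 50 °C, sealed tube, argon; then air, EtOAc, 23 °C
Reagents that add atoms: none
Why: Thermal loss of one CO from the 18-electron zerovalent chromium carbene lets the alkyne bind and insert into the Cr=C bond with its unsubstituted end joined to the carbene carbon (C5–C6); a CO ligand then inserts (C7–C8) to give a chromium-bound dienylketene, and electrocyclisation onto the dioxene CH carbon (C8–C8a) followed by tautomerisation of the cyclohexadienone gives the phenol as its Cr(CO)3 complex 19, which air strips to 20. The closest known reaction type is the Dötz benzannulation of alkenyl(alkoxy)carbene complexes made from lithiated cyclic enol ethers (dihydropyranyl and glycal-derived complexes) with terminal alkynes. The benzene ring closes by a thermal disrotatory 6π-electrocyclisation of the dienylketene in the coordination sphere of chromium, not by an ionic exo or endo cyclisation. No stereocentre is formed, and C2 and C3 are sp3 carbons outside the reacting π-system under neutral conditions, so they should pass through unchanged. The step needs regioselective insertion (allyl at C7, H at C6), secured by the large steric difference between the two ends of a terminal alkyne; it needs reaction at the alkyne and not at the isolated alkene, as expected for an electron-rich alkoxycarbene; and it needs CO insertion to win over cyclobutenone or cyclopentadiene formation, which alkenyl complexes in THF at moderate temperature favour. The methoxy group can only end at C5 because the carbene carbon sits on the dioxene carbon that carries O4.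

Step 12
Reactants: 20 (2R,3R)-7-allyl-2-Ar-5-methoxy-3-methyl-2,3-dihydro-1,4-benzodioxin-8-ol
Product: 21 (2R,3R)-7-allyl-2-Ar-5-methoxy-3-methyl-2,3-dihydro-1,4-benzodioxin-8-yl trifluoromethanesulfonate
Conditions: Tf2O, pyridine, CH2Cl2, 0 °C
Reagents that add atoms: trifluoromethanesulfonic anhydride, O=S(=O)(OS(=O)(=O)C(F)(F)F)C(F)(F)F
Why: O-sulfonylation of the only free hydroxyl turns the unwanted C8 oxygen into a leaving group for palladium and also protects the oxidation-prone para-methoxyphenol.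

Step 13
Reactants: 21 (2R,3R)-7-allyl-2-Ar-5-methoxy-3-methyl-2,3-dihydro-1,4-benzodioxin-8-yl trifluoromethanesulfonate
Product: 22 (2R,3R)-7-allyl-2-Ar-5-methoxy-3-methyl-2,3-dihydro-1,4-benzodioxine
Conditions: Pd(OAc)2 (5 mol %), dppp (6 mol %), HCO2H, Et3N, DMF, 70 °C
Reagents that add atoms: none
Why: Palladium-catalysed transfer hydrogenolysis of the aryl triflate (oxidative addition, formate exchange, decarboxylation to an arylpalladium hydride, reductive elimination) replaces C8–O by C8–H, and any palladium-hydride migration of the allyl double bond only anticipates step 14.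

Step 14
Reactants: 22 (2R,3R)-7-allyl-2-Ar-5-methoxy-3-methyl-2,3-dihydro-1,4-benzodioxine
Product: 23 (2R,3R)-2-Ar-5-methoxy-3-methyl-7-[(E)-prop-1-enyl]-2,3-dihydro-1,4-benzodioxine
Conditions: RuHCl(CO)(PPh3)3 (2 mol %), PhMe, 80 °C
Reagents that add atoms: none
Why: Ruthenium hydride-catalysed olefin isomerisation (hydrometalation and β-hydride elimination) moves the double bond into conjugation with the arene and, being reversible, should settle on the thermodynamically preferred (E)-propenyl isomer.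

Step 15
Reactants: 23 (2R,3R)-2-Ar-5-methoxy-3-methyl-7-[(E)-prop-1-enyl]-2,3-dihydro-1,4-benzodioxine
Product: 24 2,6-dimethoxy-4-{(2R,3R)-5-methoxy-3-methyl-7-[(E)-prop-1-enyl]-2,3-dihydro-1,4-benzodioxin-2-yl}phenol (CNP0227775.1)
Conditions: Bu4NF, AcOH, THF, 0 °C
Reagents that add atoms: none
Why: Fluoride cleaves the aryl Si–O bond, and the acetic acid buffer keeps the freed para-hydroxybenzylic ether from opening through a quinone methide, so C2 should not epimerise.

**Compound list**
1 | 4-bromo-2,6-dimethoxyphenol | COc1cc(Br)cc(OC)c1O | starting material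
2 | (4-bromo-2,6-dimethoxyphenoxy)triisopropylsilane | COc1cc(Br)cc(OC)c1O[Si](C(C)C)(C(C)C)C(C)C | intermediate
3 | methyl (R)-lactate | COC(=O)[C@@H](C)O | starting material
4 | methyl (R)-2-(tert-butyldimethylsilyloxy)propanoate | COC(=O)[C@@H](C)O[Si](C)(C)C(C)(C)C | intermediate
5 | (R)-2-(tert-butyldimethylsilyloxy)-N-methoxy-N-methylpropanamide | CON(C)C(=O)[C@@H](C)O[Si](C)(C)C(C)(C)C | intermediate
6 | [3,5-dimethoxy-4-(triisopropylsilyloxy)phenyl]lithium (not isolated) | [Li]c1cc(OC)c(O[Si](C(C)C)(C(C)C)C(C)C)c(OC)c1 | intermediate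
7 | (R)-2-(tert-butyldimethylsilyloxy)-1-[3,5-dimethoxy-4-(triisopropylsilyloxy)phenyl]propan-1-one | O=C(c1cc(OC)c(O[Si](C(C)C)(C(C)C)C(C)C)c(OC)c1)[C@@H](C)O[Si](C)(C)C(C)(C)C | intermediate
8 | (1R,2R)-2-(tert-butyldimethylsilyloxy)-1-[3,5-dimethoxy-4-(triisopropylsilyloxy)phenyl]propan-1-ol | O[C@H](c1cc(OC)c(O[Si](C(C)C)(C(C)C)C(C)C)c(OC)c1)[C@@H](C)O[Si](C)(C)C(C)(C)C | intermediate
9 | ethyl 2-{(1R,2R)-2-(tert-butyldimethylsilyloxy)-1-[3,5-dimethoxy-4-(triisopropylsilyloxy)phenyl]propoxy}acetate | CCOC(=O)CO[C@H](c1cc(OC)c(O[Si](C(C)C)(C(C)C)C(C)C)c(OC)c1)[C@@H](C)O[Si](C)(C)C(C)(C)C | intermediate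
10 | ethyl 2-{(1R,2R)-1-[3,5-dimethoxy-4-(triisopropylsilyloxy)phenyl]-2-hydroxypropoxy}acetate (not isolated) | CCOC(=O)CO[C@H](c1cc(OC)c(O[Si](C(C)C)(C(C)C)C(C)C)c(OC)c1)[C@@H](C)O | intermediate
11 | (5R,6R)-5-[3,5-dimethoxy-4-(triisopropylsilyloxy)phenyl]-6-methyl-1,4-dioxan-2-one | O=C1CO[C@H](c2cc(OC)c(O[Si](C(C)C)(C(C)C)C(C)C)c(OC)c2)[C@@H](C)O1 | intermediate
12 | potassium (5R,6R)-5-[3,5-dimethoxy-4-(triisopropylsilyloxy)phenyl]-6-methyl-5,6-dihydro-1,4-dioxin-2-olate (not isolated) | [K+].[O-]C1=CO[C@H](c2cc(OC)c(O[Si](C(C)C)(C(C)C)C(C)C)c(OC)c2)[C@@H](C)O1 | intermediate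
13 | (5R,6R)-5-[3,5-dimethoxy-4-(triisopropylsilyloxy)phenyl]-6-methyl-5,6-dihydro-1,4-dioxin-2-yl diphenyl phosphate | O=P(Oc1ccccc1)(Oc1ccccc1)OC1=CO[C@H](c2cc(OC)c(O[Si](C(C)C)(C(C)C)C(C)C)c(OC)c2)[C@@H](C)O1 | intermediate
14 | trimethyl{(5R,6R)-5-[3,5-dimethoxy-4-(triisopropylsilyloxy)phenyl]-6-methyl-5,6-dihydro-1,4-dioxin-2-yl}stannane | C[Sn](C)(C)C1=CO[C@H](c2cc(OC)c(O[Si](C(C)C)(C(C)C)C(C)C)c(OC)c2)[C@@H](C)O1 | intermediate
15 | {(5R,6R)-5-[3,5-dimethoxy-4-(triisopropylsilyloxy)phenyl]-6-methyl-5,6-dihydro-1,4-dioxin-2-yl}lithium (not isolated) | [Li]C1=CO[C@H](c2cc(OC)c(O[Si](C(C)C)(C(C)C)C(C)C)c(OC)c2)[C@@H](C)O1 | intermediate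
16 | lithium pentacarbonyl({(5R,6R)-5-[3,5-dimethoxy-4-(triisopropylsilyloxy)phenyl]-6-methyl-5,6-dihydro-1,4-dioxin-2-yl}carbonyl)chromate (not isolated) | [Li+].[O-]C(C1=CO[C@H](c2cc(OC)c(O[Si](C(C)C)(C(C)C)C(C)C)c(OC)c2)[C@@H](C)O1)=[Cr](=C=O)(=C=O)(=C=O)(=C=O)=C=O | intermediate
17 | pentacarbonyl{methoxy[(5R,6R)-5-[3,5-dimethoxy-4-(triisopropylsilyloxy)phenyl]-6-methyl-5,6-dihydro-1,4-dioxin-2-yl]methylidene}chromium | COC(C1=CO[C@H](c2cc(OC)c(O[Si](C(C)C)(C(C)C)C(C)C)c(OC)c2)[C@@H](C)O1)=[Cr](=C=O)(=C=O)(=C=O)(=C=O)=C=O | intermediate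
18 | pent-1-en-4-yne | C=CCC#C | starting material
19 | tricarbonyl{η6-(2R,3R)-7-allyl-2-[3,5-dimethoxy-4-(triisopropylsilyloxy)phenyl]-5-methoxy-3-methyl-2,3-dihydro-1,4-benzodioxin-8-ol}chromium, metal on the new benzene ring (not isolated) | C=CCc1cc(OC)c2c(c1O)O[C@H](c1cc(OC)c(O[Si](C(C)C)(C(C)C)C(C)C)c(OC)c1)[C@@H](C)O2.[Cr](=C=O)(=C=O)=C=O | intermediate
20 | (2R,3R)-7-allyl-2-[3,5-dimethoxy-4-(triisopropylsilyloxy)phenyl]-5-methoxy-3-methyl-2,3-dihydro-1,4-benzodioxin-8-ol | C=CCc1cc(OC)c2c(c1O)O[C@H](c1cc(OC)c(O[Si](C(C)C)(C(C)C)C(C)C)c(OC)c1)[C@@H](C)O2 | intermediate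
21 | (2R,3R)-7-allyl-2-[3,5-dimethoxy-4-(triisopropylsilyloxy)phenyl]-5-methoxy-3-methyl-2,3-dihydro-1,4-benzodioxin-8-yl trifluoromethanesulfonate | C=CCc1cc(OC)c2c(c1OS(=O)(=O)C(F)(F)F)O[C@H](c1cc(OC)c(O[Si](C(C)C)(C(C)C)C(C)C)c(OC)c1)[C@@H](C)O2 | intermediate
22 | (2R,3R)-7-allyl-2-[3,5-dimethoxy-4-(triisopropylsilyloxy)phenyl]-5-methoxy-3-methyl-2,3-dihydro-1,4-benzodioxine | C=CCc1cc(OC)c2c(c1)O[C@H](c1cc(OC)c(O[Si](C(C)C)(C(C)C)C(C)C)c(OC)c1)[C@@H](C)O2 | intermediate
23 | (2R,3R)-2-[3,5-dimethoxy-4-(triisopropylsilyloxy)phenyl]-5-methoxy-3-methyl-7-[(E)-prop-1-enyl]-2,3-dihydro-1,4-benzodioxine | C/C=C/c1cc(OC)c2c(c1)O[C@H](c1cc(OC)c(O[Si](C(C)C)(C(C)C)C(C)C)c(OC)c1)[C@@H](C)O2 | intermediate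
24 | 2,6-dimethoxy-4-{(2R,3R)-5-methoxy-3-methyl-7-[(E)-prop-1-enyl]-2,3-dihydro-1,4-benzodioxin-2-yl}phenol (CNP0227775.1) | C/C=C/c1cc(OC)c2c(c1)O[C@H](c1cc(OC)c(O)c(OC)c1)[C@@H](C)O2 | target

**Count**
Total steps: 15. Longest linear sequence: 14 steps (3 to 24, steps 2–15); the aryl bromide branch (step 1) joins at step 4.

**Steps most likely to fail**

Risk 1, step 11. After CO loss, alkyne insertion may not be followed cleanly by CO insertion and ring closure: the volatile skipped enyne can oligomerise on chromium or occupy the metal through its alkene. The fallback keeps the benzannulation but no longer lets the alkyne carry the allyl group. It sets out from 17, which is heated in THF at 50 °C with ethynyltrimethylsilane as a sterically biased acetylene equivalent. The silyl group of the cyclohexadienone is expected to shift from carbon to oxygen, giving the aryl trimethylsilyl ether (2R,3R)-2-Ar-5-methoxy-3-methyl-8-(trimethylsilyloxy)-2,3-dihydro-1,4-benzodioxine F1. Dilute citric acid on work-up hydrolyses this to the C7-unsubstituted phenol (2R,3R)-2-Ar-5-methoxy-3-methyl-2,3-dihydro-1,4-benzodioxin-8-ol F2. O-allylation (allyl bromide, K2CO3, acetone) gives the allyl ether (2R,3R)-8-(allyloxy)-2-Ar-5-methoxy-3-methyl-2,3-dihydro-1,4-benzodioxine F3. Aromatic Claisen rearrangement (PhNEt2, 190 °C) then moves the allyl group to C7, the only free ortho position, and the route is rejoined at 20.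

Risk 2, step 9. Oxidative addition into the electron-rich ketene acetal phosphate may be slow, so that hydrolysis back to the lactone competes, and the α-alkoxyvinylstannane may protodestannylate on purification. The fallback avoids tin and vinyllithium chemistry and brings in the carbene carbon by carbonylation. It sets out from 13: Pd(PPh3)4, CO (1 atm), MeOH and Et3N in DMF at 60 °C should give methyl (5R,6R)-5-Ar-6-methyl-5,6-dihydro-1,4-dioxine-2-carboxylate F4. LiOH in aqueous THF at 0 °C gives (5R,6R)-5-Ar-6-methyl-5,6-dihydro-1,4-dioxine-2-carboxylic acid F5. Treatment with 1-chloro-N,N,2-trimethylprop-1-en-1-amine in CH2Cl2, under neutral conditions, gives the acid chloride (5R,6R)-5-Ar-6-methyl-5,6-dihydro-1,4-dioxine-2-carbonyl chloride F6. This acylates Na2Cr(CO)5 (made from Cr(CO)6 and sodium naphthalenide in THF at −78 °C) to give the sodium acylchromate, sodium pentacarbonyl{[(5R,6R)-5-Ar-6-methyl-5,6-dihydro-1,4-dioxin-2-yl]carbonyl}chromate F7. O-methylation with MeOTf returns to the route at 17, bypassing 14 to 16.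

Risk 3, step 5. Facial selectivity may be poor, because the TBS ether is only moderately bulky and the Felkin–Anh preference could erode, giving the anti alcohol and later the cis-benzodioxane. The fallback moves stereocontrol from the substrate to a chiral catalyst. It sets out from 7, which is reduced by Noyori transfer hydrogenation with RuCl[(S,S)-TsDPEN](p-cymene) in HCO2H/Et3N at 25–40 °C. The (S,S) enantiomer is the one expected, by analogy with simple aryl alkyl ketones, to give the 1R carbinol. The route is rejoined at 8 and no new compound is made.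

**Further compounds**
F1 | step 11 | (2R,3R)-2-[3,5-dimethoxy-4-(triisopropylsilyloxy)phenyl]-5-methoxy-3-methyl-8-(trimethylsilyloxy)-2,3-dihydro-1,4-benzodioxine | c1cc(OC)c2c(c1O[Si](C)(C)C)O[C@H](c1cc(OC)c(O[Si](C(C)C)(C(C)C)C(C)C)c(OC)c1)[C@@H](C)O2
F2 | step 11 | (2R,3R)-2-[3,5-dimethoxy-4-(triisopropylsilyloxy)phenyl]-5-methoxy-3-methyl-2,3-dihydro-1,4-benzodioxin-8-ol | c1cc(OC)c2c(c1O)O[C@H](c1cc(OC)c(O[Si](C(C)C)(C(C)C)C(C)C)c(OC)c1)[C@@H](C)O2
F3 | step 11 | (2R,3R)-8-(allyloxy)-2-[3,5-dimethoxy-4-(triisopropylsilyloxy)phenyl]-5-methoxy-3-methyl-2,3-dihydro-1,4-benzodioxine | c1cc(OC)c2c(c1OCC=C)O[C@H](c1cc(OC)c(O[Si](C(C)C)(C(C)C)C(C)C)c(OC)c1)[C@@H](C)O2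
F4 | step 9 | methyl (5R,6R)-5-[3,5-dimethoxy-4-(triisopropylsilyloxy)phenyl]-6-methyl-5,6-dihydro-1,4-dioxine-2-carboxylate | COC(=O)C1=CO[C@H](c2cc(OC)c(O[Si](C(C)C)(C(C)C)C(C)C)c(OC)c2)[C@@H](C)O1
F5 | step 9 | (5R,6R)-5-[3,5-dimethoxy-4-(triisopropylsilyloxy)phenyl]-6-methyl-5,6-dihydro-1,4-dioxine-2-carboxylic acid | OC(=O)C1=CO[C@H](c2cc(OC)c(O[Si](C(C)C)(C(C)C)C(C)C)c(OC)c2)[C@@H](C)O1
F6 | step 9 | (5R,6R)-5-[3,5-dimethoxy-4-(triisopropylsilyloxy)phenyl]-6-methyl-5,6-dihydro-1,4-dioxine-2-carbonyl chloride | ClC(=O)C1=CO[C@H](c2cc(OC)c(O[Si](C(C)C)(C(C)C)C(C)C)c(OC)c2)[C@@H](C)O1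
F7 | step 9 | sodium pentacarbonyl({(5R,6R)-5-[3,5-dimethoxy-4-(triisopropylsilyloxy)phenyl]-6-methyl-5,6-dihydro-1,4-dioxin-2-yl}carbonyl)chromate | [Na+].[O-]C(C1=CO[C@H](c2cc(OC)c(O[Si](C(C)C)(C(C)C)C(C)C)c(OC)c2)[C@@H](C)O1)=[Cr](=C=O)(=C=O)(=C=O)(=C=O)=C=O
F0 | step 5 | none | none
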